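**Retrosynthetic overview**
1. Target 16 ⇐ veratroylation of epoxy-diol 14 ⇐ OH-directed epoxidation of 13 ⇐ chelation-controlled reduction of the trans-fused β-hydroxy ketone 12.
2. 12 (seven-membered ring, quaternary C1, C8=C9, C6 oxygen) ⇐ [3,3]-sigmatropic (Cope) rearrangement of the 1-silyloxy-1,2-divinylcyclopropane 10, which forms C1–C10.
3. 10 ⇐ Simmons–Smith methylenation of silyloxytriene 9 ⇐ crotylation, oxidation and enol silylation of cyclopentenecarbaldehyde 5.
4. 5 ⇐ ozonolysis/aldol ring contraction of allylic acetate 3 ⇐ SeO2 hydroxylation and acetylation of (R)-terpinen-4-ol 1, which supplies C4; every other centre is relayed from it.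
5. Ring order: five-membered ring first (ring contraction of the bought cyclohexene), seven-membered ring second (Cope).

Assumption: (R)-(−)-terpinen-4-ol is used as commercial material of high enantiomeric purity.
Locants follow daucane numbering: C1 = angular-methyl carbon; C2 (OAc), C3, C4 (OH, isopropyl) complete the five-membered ring; C5 = ring-fusion CH; C6 (aroyloxy), C7, C8 (methyl), C9, C10 complete the seven-membered ring. β = the face of the C1 methyl.

**Step 1**
Reactants: 1 (R)-(−)-terpinen-4-ol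
Product: 2 (1S,3S)-4-methyl-1-(propan-2-yl)cyclohex-4-ene-1,3-diol
Conditions: SeO2 (30 mol %), t-BuOOH (2 equiv), CH2Cl2, 0 °C → rt
Reagents that add atoms: selenium dioxide O=[Se]=O; tert-butyl hydroperoxide CC(C)(C)OO
Why: Riley–Sharpless allylic hydroxylation (ene reaction, then [2,3]-sigmatropic shift) oxidises the ring CH2 next to the methyl-bearing olefin carbon and delivers OH pseudo-axially, trans to the equatorial isopropyl and cis to the tertiary OH, which sets the future C2.

**Step 2**
Reactants: 2 (1S,3S)-4-methyl-1-(propan-2-yl)cyclohex-4-ene-1,3-diol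
Product: 3 (1S,5S)-5-hydroxy-2-methyl-5-(propan-2-yl)cyclohex-2-en-1-yl acetate
Conditions: Ac2O, pyridine, DMAP (cat.), CH2Cl2, 0 °C
Reagents that add atoms: acetic anhydride CC(=O)OC(C)=O
Why: Pyridine/DMAP acylation touches only the secondary allylic alcohol (the tertiary one is inert) and installs the acetate that is carried unchanged into the target.

**Step 3**
Reactants: 3 (1S,5S)-5-hydroxy-2-methyl-5-(propan-2-yl)cyclohex-2-en-1-yl acetate
Product: 4 (3S,5R)-5-hydroxy-2,7-dioxo-5-(propan-2-yl)heptan-3-yl acetate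
Conditions: O3, CH2Cl2–MeOH, −78 °C; Me2S, −78 °C → rt
Reagents that add atoms: ozone [O-][O+]=O
Why: Ozonolysis with reductive work-up cleaves the only C=C to the methyl ketone (future C1) and the aldehyde (future C6) without touching either stereocentre.

**Step 4**
Reactants: 4 (3S,5R)-5-hydroxy-2,7-dioxo-5-(propan-2-yl)heptan-3-yl acetate
Product: 5 (1S,4S)-3-formyl-4-hydroxy-2-methyl-4-(propan-2-yl)cyclopent-2-en-1-yl acetate
Conditions: piperidine (0.3 equiv), AcOH (0.3 equiv), PhH, 4 Å sieves, 40 °C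
Reagents that add atoms: none
Why: Amine-catalysed intramolecular aldol condensation (enamine of the aldehyde onto the activated α-acetoxy methyl ketone, 5-exo, then dehydration) closes the cyclopentenecarbaldehyde, the same mode as the classical cyclisation of limonene-derived keto-aldehydes.

**Step 5**
Reactants: 5 (1S,4S)-3-formyl-4-hydroxy-2-methyl-4-(propan-2-yl)cyclopent-2-en-1-yl acetate; 6 crotyl bromide
Product: 7 (1S,4S)-4-hydroxy-3-(1-hydroxy-2-methylbut-3-en-1-yl)-2-methyl-4-(propan-2-yl)cyclopent-2-en-1-yl acetate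
Conditions: Zn dust, THF, 0 °C → rt; aq NH4Cl work-up
Reagents that add atoms: none
Why: Zinc Barbier crotylation adds chemoselectively to the aldehyde (acetate and free tertiary OH tolerated) through the γ-carbon (SE2′) to give the branched homoallylic alcohol, whose two new centres are erased in steps 6 and 7.

**Step 6**
Reactants: 7 (1S,4S)-4-hydroxy-3-(1-hydroxy-2-methylbut-3-en-1-yl)-2-methyl-4-(propan-2-yl)cyclopent-2-en-1-yl acetate
Product: 8 (1S,4S)-4-hydroxy-2-methyl-3-(2-methylbut-3-enoyl)-4-(propan-2-yl)cyclopent-2-en-1-yl acetate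
Conditions: Dess–Martin periodinane, NaHCO3, CH2Cl2, 0 °C
Reagents that add atoms: none
Why: Dess–Martin oxidation of the secondary alcohol gives the β,γ-unsaturated ketone under buffered, non-isomerising conditions; the tertiary alcohol cannot be oxidised.

**Step 7**
Reactants: 8 (1S,4S)-4-hydroxy-2-methyl-3-(2-methylbut-3-enoyl)-4-(propan-2-yl)cyclopent-2-en-1-yl acetate
Product: 9 (1S,4S)-2-methyl-3-[2-methyl-1-(triethylsilyloxy)buta-1,3-dien-1-yl]-4-(propan-2-yl)-4-(triethylsilyloxy)cyclopent-2-en-1-yl acetate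
Conditions: Et3SiOTf (2.5 equiv), Et3N (4 equiv), CH2Cl2, −40 → 0 °C
Reagents that add atoms: triethylsilyl trifluoromethanesulfonate CC[Si](CC)(CC)OS(=O)(=O)C(F)(F)F
Why: Soft enolisation removes the doubly activated α-H to give the conjugated 2-silyloxy-diene and also silylates the tertiary alcohol, which removes its directing effect and adds bulk to the β face.

**Step 8**
Reactants: 9 (1S,4S)-2-methyl-3-[2-methyl-1-(triethylsilyloxy)buta-1,3-dien-1-yl]-4-(propan-2-yl)-4-(triethylsilyloxy)cyclopent-2-en-1-yl acetate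
Product: 11 (1S,2S,4S)-2-acetoxy-4,6-bis(triethylsilyloxy)dauca-5,8-diene, via silyloxy-divinylcyclopropane 10 (not isolated)
Conditions: Et2Zn (3 equiv), CH2I2 (6 equiv), PhMe, 0 °C → rt; pyridine, filter; filtrate 120 °C (sealed), 6 h
Reagents that add atoms: diiodomethane ICI
Why: Furukawa–Simmons–Smith methylenation is fastest at the electron-rich silyl enol ether double bond, and the resulting divinylcyclopropane undergoes the Cope ([3,3]) rearrangement to the cycloheptadiene (trans isomers first epimerise thermally); C10 bonds to C1 on the face anti to the C2 acetate and C4 silyl ether, setting the quaternary C1 (methyl β) and placing C8=C9 and the C6 enol ether.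

**Step 9**
Reactants: 11 (1S,2S,4S)-2-acetoxy-4,6-bis(triethylsilyloxy)dauca-5,8-diene
Product: 12 (1S,2S,4S,5S)-2-acetoxy-4-hydroxydauc-8-en-6-one
Conditions: HF·pyridine, pyridine, THF, 0 °C → rt
Reagents that add atoms: none
Why: Fluoride desilylation frees the tertiary alcohol and the enol, whose kinetic protonation at C5 occurs on the α face (β face screened by the pseudo-axial C1 methyl and the C4 oxygen) to give the trans-fused ketone, also the isomer expected at equilibrium (C6 anti to isopropyl, hydrogen-bonded to 4-OH).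

**Step 10**
Reactants: 12 (1S,2S,4S,5S)-2-acetoxy-4-hydroxydauc-8-en-6-one
Product: 13 (1S,2S,4S,5R,6S)-2-acetoxydauc-8-ene-4,6-diol
Conditions: Et2BOMe (1.1 equiv), THF–MeOH 4:1, −78 °C; NaBH4; AcOH quench, MeOH co-evaporation
Reagents that add atoms: none
Why: Narasaka–Prasad reduction: the boron chelate between 4-OH and the C6 carbonyl is attacked by external hydride from the α face (anti to the angular methyl, as for 11-oxo steroids), giving the 4,6-syn diol (6β-OH) while the acetate survives at −78 °C.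

**Step 11**
Reactants: 13 (1S,2S,4S,5R,6S)-2-acetoxydauc-8-ene-4,6-diol
Product: 14 (1S,2S,4S,5R,6S,8R,9S)-2-acetoxy-8,9-epoxydaucane-4,6-diol
Conditions: VO(acac)2 (5 mol %), t-BuOOH (1.5 equiv), CH2Cl2, 0 °C → rt
Reagents that add atoms: tert-butyl hydroperoxide CC(C)(C)OO
Why: Vanadium-catalysed hydroxyl-directed epoxidation: the homoallylic 6β-OH binds the vanadium peroxide and delivers oxygen to the same (β) face of the only olefin, setting C8 and C9.

**Step 12**
Reactants: 14 (1S,2S,4S,5R,6S,8R,9S)-2-acetoxy-8,9-epoxydaucane-4,6-diol; 15 3,4-dimethoxybenzoyl chloride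
Product: 16 (1S,2S,4S,5R,6S,8R,9S)-2-acetoxy-8,9-epoxy-4-hydroxydaucan-6-yl 3,4-dimethoxybenzoate (CNP0330776.1)
Conditions: Et3N, DMAP (0.3 equiv), CH2Cl2, rt → 35 °C
Reagents that add atoms: none
Why: DMAP-catalysed acylation (nucleophilic catalysis) esterifies the secondary 6-OH only; the tertiary 4-OH does not react and the basic medium leaves epoxide and acetate intact.

**Compound list**
1 | (R)-(−)-terpinen-4-ol, (1R)-4-methyl-1-(propan-2-yl)cyclohex-3-en-1-ol | CC1=CC[C@@](O)(C(C)C)CC1 | starting material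
2 | (1S,3S)-4-methyl-1-(propan-2-yl)cyclohex-4-ene-1,3-diol (OH groups cis) | CC1=CC[C@@](O)(C(C)C)C[C@@H]1O | intermediate
3 | (1S,5S)-5-hydroxy-2-methyl-5-(propan-2-yl)cyclohex-2-en-1-yl acetate | CC1=CC[C@@](O)(C(C)C)C[C@@H]1OC(C)=O | intermediate
4 | (3S,5R)-5-hydroxy-2,7-dioxo-5-(propan-2-yl)heptan-3-yl acetate | CC(=O)[C@@H](OC(C)=O)C[C@](O)(C(C)C)CC=O | intermediate
5 | (1S,4S)-3-formyl-4-hydroxy-2-methyl-4-(propan-2-yl)cyclopent-2-en-1-yl acetate (OAc and OH cis) | O=CC1=C(C)[C@@H](OC(C)=O)C[C@]1(O)C(C)C | intermediate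
6 | crotyl bromide, (E)-1-bromobut-2-ene | C/C=C/CBr | starting material
7 | (1S,4S)-4-hydroxy-3-(1-hydroxy-2-methylbut-3-en-1-yl)-2-methyl-4-(propan-2-yl)cyclopent-2-en-1-yl acetate (side-chain diastereomer mixture) | C=CC(C)C(O)C1=C(C)[C@@H](OC(C)=O)C[C@]1(O)C(C)C | intermediate
8 | (1S,4S)-4-hydroxy-2-methyl-3-(2-methylbut-3-enoyl)-4-(propan-2-yl)cyclopent-2-en-1-yl acetate (epimers at the side-chain α-carbon) | C=CC(C)C(=O)C1=C(C)[C@@H](OC(C)=O)C[C@]1(O)C(C)C | intermediate
9 | (1S,4S)-2-methyl-3-[2-methyl-1-(triethylsilyloxy)buta-1,3-dien-1-yl]-4-(propan-2-yl)-4-(triethylsilyloxy)cyclopent-2-en-1-yl acetate (E/Z mixture) | C=CC(C)=C(O[Si](CC)(CC)CC)C1=C(C)[C@@H](OC(C)=O)C[C@]1(O[Si](CC)(CC)CC)C(C)C | intermediate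
10 | (1S,4S)-3-[2-ethenyl-2-methyl-1-(triethylsilyloxy)cyclopropyl]-2-methyl-4-(propan-2-yl)-4-(triethylsilyloxy)cyclopent-2-en-1-yl acetate (cyclopropane diastereomers) | C=CC1(C)CC1(O[Si](CC)(CC)CC)C2=C(C)[C@@H](OC(C)=O)C[C@]2(O[Si](CC)(CC)CC)C(C)C | intermediate (not isolated)
11 | (1S,2S,4S)-2-acetoxy-4,6-bis(triethylsilyloxy)dauca-5,8-diene (1β-CH3, 2β-OAc, 4β-OSiEt3) | CC[Si](CC)(CC)OC1=C2[C@@](O[Si](CC)(CC)CC)(C(C)C)C[C@H](OC(C)=O)[C@@]2(C)CC=C(C)C1 | intermediate
12 | (1S,2S,4S,5S)-2-acetoxy-4-hydroxydauc-8-en-6-one (2β-OAc, 4β-OH, 5α-H, trans-fused) | O=C1[C@@H]2[C@@](O)(C(C)C)C[C@H](OC(C)=O)[C@@]2(C)CC=C(C)C1 | intermediate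
13 | (1S,2S,4S,5R,6S)-2-acetoxydauc-8-ene-4,6-diol (6β-OH) | O[C@@H]1[C@@H]2[C@@](O)(C(C)C)C[C@H](OC(C)=O)[C@@]2(C)CC=C(C)C1 | intermediate
14 | (1S,2S,4S,5R,6S,8R,9S)-2-acetoxy-8,9-epoxydaucane-4,6-diol (8β,9β-epoxide) | O[C@@H]1[C@@H]2[C@@](O)(C(C)C)C[C@H](OC(C)=O)[C@@]2(C)C[C@@H]3O[C@]3(C)C1 | intermediate
15 | 3,4-dimethoxybenzoyl chloride (veratroyl chloride) | COc1ccc(cc1OC)C(Cl)=O | starting material
16 | (1S,2S,4S,5R,6S,8R,9S)-2-acetoxy-8,9-epoxy-4-hydroxydaucan-6-yl 3,4-dimethoxybenzoate | COc1ccc(C(=O)O[C@H]2C[C@@]3(C)O[C@H]3C[C@]3(C)[C@@H](OC(C)=O)C[C@](O)(C(C)C)[C@@H]23)cc1OC | target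

**Totals**
Total steps: 12. Longest linear sequence: 12 (1 → 16).

**Three steps most likely to fail**

Step 1 (SeO2 hydroxylation). Risks: competing oxidation of the vinylic methyl, a poor cis/trans ratio at the new carbinol, and partial allylic transposition of the selenium ester. The transposed cis-diol is the enantiomer of 2, so the ee of 2 must be checked. Fallback: setting out from 1, the oxidation is driven through to the enone (S)-5-hydroxy-2-methyl-5-(propan-2-yl)cyclohex-2-en-1-one F1 (SeO2/t-BuOOH, then MnO2 on the crude mixture of epimeric allylic alcohols, which converge). The carbinol centre is then set by hydride instead of by the oxidant: chelation-controlled 1,2-reduction (Et2BOMe, NaBH4, −78 °C) brings hydride in anti to the boron bridge from the axial tertiary oxygen, gives the cis-diol and comes back to the route at 2. This fallback does not cure loss of ee by transposition.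

Step 4 (aldol ring contraction). Risks: the free tertiary β-hydroxy aldehyde can dehydrate or undergo retro-aldol cleavage under amine catalysis and can lactolise onto the ketone; the α-acetoxy ketone centre can epimerise. Fallback: setting out from 3, the tertiary alcohol is taken out of play before the ring is opened. Et3SiOTf/2,6-lutidine gives (1S,5S)-2-methyl-5-(propan-2-yl)-5-(triethylsilyloxy)cyclohex-2-en-1-yl acetate F2. Ozonolysis (O3; Me2S) gives (3S,5R)-2,7-dioxo-5-(propan-2-yl)-5-(triethylsilyloxy)heptan-3-yl acetate F3. Cyclodehydration with Bn2NH·CF3CO2H gives (1S,4S)-3-formyl-2-methyl-4-(propan-2-yl)-4-(triethylsilyloxy)cyclopent-2-en-1-yl acetate F4. HF·pyridine then removes the silyl group and the sequence comes back to the route at 5.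

Step 8 (methylenation/Cope). Risks: the target double bond is a hindered tetrasubstituted enol ether in a triene; the E/Z mixture of 9 gives trans-divinylcyclopropanes that must epimerise before rearranging, in competition with a homodienyl 1,5-hydrogen shift; and facial selectivity at C1 rests on the C2 acetate and C4 silyl ether outweighing the α-isopropyl group. Fallback: setting out from 5, the cyclopropane is built from the other side. Chemoselective methyl addition (MeTi(OiPr)3) gives (1S,4S)-4-hydroxy-3-(1-hydroxyethyl)-2-methyl-4-(propan-2-yl)cyclopent-2-en-1-yl acetate F5. Dess–Martin oxidation gives the methyl ketone (1S,4S)-3-acetyl-4-hydroxy-2-methyl-4-(propan-2-yl)cyclopent-2-en-1-yl acetate F6. Et3SiOTf/Et3N gives the 2-silyloxydiene (1S,4S)-2-methyl-4-(propan-2-yl)-4-(triethylsilyloxy)-3-[1-(triethylsilyloxy)ethenyl]cyclopent-2-en-1-yl acetate F7. Rh2(OAc)4-catalysed transfer of methyl(vinyl)carbene, generated in situ from but-3-en-2-one N-[2-(trifluoromethyl)benzenesulfonyl]hydrazone and NaH, to the unhindered terminal enol-ether double bond of F7 (tandem cyclopropanation/Cope, a formal (4+3) cycloaddition) should favour the cis-divinyl isomer. This comes back to the route at 10, which rearranges to 11 below 80 °C as in step 8.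

**Further compounds**
F1 | step 1 | (S)-5-hydroxy-2-methyl-5-(propan-2-yl)cyclohex-2-en-1-one | CC1=CC[C@@](O)(C(C)C)CC1=O
F2 | step 4 | (1S,5S)-2-methyl-5-(propan-2-yl)-5-(triethylsilyloxy)cyclohex-2-en-1-yl acetate | CC1=CC[C@@](O[Si](CC)(CC)CC)(C(C)C)C[C@@H]1OC(C)=O
F3 | step 4 | (3S,5R)-2,7-dioxo-5-(propan-2-yl)-5-(triethylsilyloxy)heptan-3-yl acetate | CC(=O)[C@@H](OC(C)=O)C[C@](O[Si](CC)(CC)CC)(C(C)C)CC=O
F4 | step 4 | (1S,4S)-3-formyl-2-methyl-4-(propan-2-yl)-4-(triethylsilyloxy)cyclopent-2-en-1-yl acetate | O=CC1=C(C)[C@@H](OC(C)=O)C[C@]1(O[Si](CC)(CC)CC)C(C)C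
F5 | step 8 | (1S,4S)-4-hydroxy-3-(1-hydroxyethyl)-2-methyl-4-(propan-2-yl)cyclopent-2-en-1-yl acetate | CC(O)C1=C(C)[C@@H](OC(C)=O)C[C@]1(O)C(C)C
F6 | step 8 | (1S,4S)-3-acetyl-4-hydroxy-2-methyl-4-(propan-2-yl)cyclopent-2-en-1-yl acetate | CC(=O)C1=C(C)[C@@H](OC(C)=O)C[C@]1(O)C(C)C
F7 | step 8 | (1S,4S)-2-methyl-4-(propan-2-yl)-4-(triethylsilyloxy)-3-[1-(triethylsilyloxy)ethenyl]cyclopent-2-en-1-yl acetate | C=C(O[Si](CC)(CC)CC)C1=C(C)[C@@H](OC(C)=O)C[C@]1(O[Si](CC)(CC)CC)C(C)C
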